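Readings and results are calculated for substances that don't exist, noise included.

The amounts first: at 0.833 d the south-east run holds 35.0% target and the north-west run 35.2%, though their starting material stood at 0.094 M and 0.21 M. Your hunch that concentration moves the yield therefore finds no support in these readings. The south-west run, at 0.14 M between those two but with 2 equiv of second substrate, reads 20.4% at 0.167 d.

| flask | starting material | coupling partner | second substrate | remark | time |
|---|---|---|---|---|---|
| south-east | 0.094 M | 0.90 equiv | 1 equiv | run made earlier |  |
| north-west | 0.21 M | 0.90 equiv | 1 equiv | run made earlier |  |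
| south-west | 0.14 M | 0.90 equiv | 2 equiv | run made earlier |  |
| flask | 0.14 M | 0.900 equiv | 1.00 equiv |  | 15 d |

| run | time / d | target / % | starting material / % |
|---|---|---|---|
| south-east | 0.167 | 33.1 | 10.3 |
| south-east | 0.833 | 35.0 | 0 |
| south-east | 4.00 | 31.0 | 0 |
| south-east | 20.0 | 17.2 | 0 |
| north-west | 0.167 | 35.9 | 0.7 |
| north-west | 0.833 | 35.2 | 0.4 |
| north-west | 4.00 | 31.3 | 0.2 |
| north-west | 20.0 | 17.0 | 0 |
| south-west | 0.167 | 20.4 | 0.1 |
| south-west | 0.833 | 20.0 | 0.7 |
| south-west | 4.00 | 18.1 | 0.1 |
| south-west | 20.0 | 9.4 | 0 |

(each reading ± 0.5 percentage points)



1. the moment within 15 d at which there is most target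
2. the amount of target, in percent of the starting material charged, at that time

I take the fast loss of starting material as settled and read the north-west run at 0.167 d, when 0.7% of it remains. This gives the split:

s = 0.622

The split is target per part of starting material lost elsewhere, scaled by second substrate over coupling partner; it is a selectivity factor. The south-west run gives 0.570, which is close. For the flask, with 0.900 equiv of coupling partner and 1.00 equiv of second substrate, I reckon:

target = 35.9%

The north-west readings put the target's decay at 0.0380 d⁻¹. Scaling the south-east loss of starting material to 0.14 M gives 20.3 d⁻¹, far faster than that decay. By my estimate the two flows balance in the flask at: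

t = ln(loss/decay)/loss = 0.310 d

The forecast gives 35.8% (35.1% to 36.5%) at 0.4 d (0.2 d to 0.8 d), holding that “The maximum comes when formation equals decay”.

The flask gives 36.0% at 0.393 d.

    starting material + coupling partner → target (k = 0.00105 L mol⁻¹ s⁻¹)
    second substrate + coupling partner → second product (k = 1.15 × 10⁻⁴ L mol⁻¹ s⁻¹)
    starting material + second substrate → cross product (k = 0.00200 L mol⁻¹ s⁻¹)
    coupling partner → decomposed reagent (k = 4.92 × 10⁻⁶ s⁻¹)
    target → over-reaction product (k = 4.30 × 10⁻⁷ s⁻¹)

In the flask, starting material has a half-life of 1.0 h by the step to cross product at 0.0222 d, far shorter than the 18.7 d of target going to over-reaction product; at 0.393 d the flask holds 63.3% cross product beside 36.0% target, where the split gave 35.9%. With 0.250 equiv of second substrate, the split gives 69.1% and that neighbour flask reaches 70.3%.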